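**Plan**

- Retrosynthesis: ring A is cut at C4a–C5 and C8–C8a (flavanone numbering). Ring C is then a 2-aryl-2,3-dihydro-4H-pyran-4-one whose enol ether double bond is the C4a=C8a edge of ring A, and C5–C8 (H, prenyl, OH, H) are a 2-prenyl-1-methoxy-3-siloxybutadiene.
- A phenylsulfinyl group on the carbon that becomes C4a activates that double bond and later leaves together with the cis hydrogen at C8a. A sulfoxide is chosen over a sulfone because this hydrogen is syn to the leaving group and not acidic.
- Ring C is cut at O1–C8a and C2–C3 (hetero-Diels–Alder reaction of a chromene aldehyde with Danishefsky's diene). The C–S bond goes back to an α-iodo enone, and the dimethylpyran ring on ring B to an aryl propargyl ether.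
- Forward: dimethylpyran ring on ring B (steps 1–2), ring C (step 3), sulfur at the future C4a (steps 4–6), diene from 6-methylhept-5-en-2-one (steps 7–9), ring A last (step 10), which gives the free phenol directly.
- Stereochemistry: the only stereocentre, C2, is set in step 3 by the BINOL–titanium catalyst and is not touched again. The centres made in step 10 are erased by aromatisation.

Key step: step 10

Assumption: the catalyst from (S)-BINOL and Ti(OiPr)4 is taken to direct the diene to the Si face of the aryl aldehyde, the sense it shows in aldehyde allylation, which corresponds to the (S)-dihydropyranone; if the first batch proves to be the (R)-series, (R)-BINOL is used instead.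

Remark: sulfoxide 12 is carried as a mixture of epimers at sulfur, which is of no consequence because sulfur is lost in step 10.

**Route**

Step 1
Reactants: 1 2-methylbut-3-yn-2-ol; 2 4-hydroxybenzaldehyde
Product: 4 4-[(2-methylbut-3-yn-2-yl)oxy]benzaldehyde, via 2-methylbut-3-yn-2-yl trifluoroacetate 3 (not isolated)
Conditions: 1, (CF3CO)2O, DBU, MeCN, −5 °C; then 2, DBU, CuCl2·2H2O (0.1 mol%), 0 °C
Reagents that add atoms: none
Why: Copper-catalysed propargylic etherification of a phenol with a tertiary propargyl trifluoroacetate made in the flask is the standard entry to 1,1-dimethylpropargyl aryl ethers and works best with electron-poor phenols such as 2.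

Step 2
Reactants: 4 4-[(2-methylbut-3-yn-2-yl)oxy]benzaldehyde
Product: 6 2,2-dimethyl-2H-chromene-6-carbaldehyde, via 3-(3-methylbuta-1,2-dienyl)-4-hydroxybenzaldehyde 5 (not isolated)
Conditions: PhNEt2, 190 °C
Reagents that add atoms: none
Why: An aromatic propargyl Claisen rearrangement should give allenyl phenol 5, which closes to the chromene by a 1,5-hydrogen shift and oxa-6π electrocyclisation, the classical chromene synthesis.

Step 3
Reactants: 6 2,2-dimethyl-2H-chromene-6-carbaldehyde; 7 Danishefsky's diene, (E)-1-methoxy-3-(trimethylsilyloxy)buta-1,3-diene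
Product: 9 (S)-2-(2,2-dimethyl-2H-chromen-6-yl)-2,3-dihydro-4H-pyran-4-one, via Mukaiyama aldol silyl ether 8 (not isolated)
Conditions: (S)-BINOL (20 mol%), Ti(OiPr)4 (10 mol%), 4 Å MS, Et2O, −20 °C; then CF3CO2H, CH2Cl2, 0 °C
Reagents that add atoms: none
Why: In this Keck-type formal hetero-Diels–Alder reaction the chiral BINOL–titanium complex controls a Mukaiyama aldol addition of the diene to the Si face of the aldehyde, which sets C2 as S, and brief acid closes 8 to the pyranone with loss of methanol and the silyl group; para-alkoxybenzaldehydes are established substrates.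

Step 4
Reactants: 9 (S)-2-(2,2-dimethyl-2H-chromen-6-yl)-2,3-dihydro-4H-pyran-4-one
Product: 10 (S)-2-(2,2-dimethyl-2H-chromen-6-yl)-5-iodo-2,3-dihydro-4H-pyran-4-one
Conditions: I2, pyridine, CH2Cl2, 0 °C to rt
Reagents that add atoms: iodine, II
Why: Johnson α-iodination of an enone (pyridine adds to the β-carbon, the enolate is iodinated, pyridine is expelled) is routine for dihydropyranones, places iodine only at C5, and the weak base should not enolise C3.

Step 5
Reactants: 10 (S)-2-(2,2-dimethyl-2H-chromen-6-yl)-5-iodo-2,3-dihydro-4H-pyran-4-one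
Product: 11 (S)-2-(2,2-dimethyl-2H-chromen-6-yl)-5-(phenylsulfanyl)-2,3-dihydro-4H-pyran-4-one
Conditions: Bu3SnSPh, Pd(PPh3)4 (5 mol%), PhMe, 90 °C
Reagents that add atoms: tributyl(phenylthio)stannane, CCCC[Sn](CCCC)(CCCC)Sc1ccccc1
Why: In this Migita–Kosugi C–S coupling zerovalent palladium inserts into the alkenyl C–I bond, the phenylthio group is transferred from tin and reductive elimination follows; the neutral medium without free thiolate should avoid conjugate addition to the vinylogous ester and base-induced opening of ring C.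

Step 6
Reactants: 11 (S)-2-(2,2-dimethyl-2H-chromen-6-yl)-5-(phenylsulfanyl)-2,3-dihydro-4H-pyran-4-one
Product: 12 (2S)-2-(2,2-dimethyl-2H-chromen-6-yl)-5-(phenylsulfinyl)-2,3-dihydro-4H-pyran-4-one (both epimers at sulfur)
Conditions: mCPBA (1.0 equiv), NaHCO3, CH2Cl2, −78 °C
Reagents that add atoms: 3-chloroperoxybenzoic acid, O=C(OO)c1cccc(Cl)c1
Why: Peracid oxidation of a sulfide to the sulfoxide is far faster at −78 °C than epoxidation of the chromene double bond, and one equivalent should stop short of the sulfone.

Step 7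
Reactants: 13 6-methylhept-5-en-2-one
Product: 14 3-(dimethoxymethyl)-6-methylhept-5-en-2-one (racemic)
Conditions: HC(OMe)3, BF3·OEt2, CH2Cl2, −30 °C; then 13, i-Pr2NEt, −78 °C to rt
Reagents that add atoms: trimethyl orthoformate, COC(OC)OC
Why: In this Mock–Tsou α-dialkoxymethylation the dialkoxycarbenium ion made in the flask is captured by the boron enolate of the ketone, which forms under these acidic conditions at the more substituted α-carbon (C3) and is much more nucleophilic than the trisubstituted olefin.

Step 8
Reactants: 14 3-(dimethoxymethyl)-6-methylhept-5-en-2-one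
Product: 15 (E)-3-(methoxymethylene)-6-methylhept-5-en-2-one
Conditions: PPTS (10 mol%), PhMe, reflux, 4 Å MS
Reagents that add atoms: none
Why: Acid-catalysed loss of methanol from a β-keto acetal gives the β-methoxy enone under equilibrating conditions, which should favour the E isomer with methoxy trans to the acetyl group.

Step 9
Reactants: 15 (E)-3-(methoxymethylene)-6-methylhept-5-en-2-one
Product: 16 (E)-1-methoxy-2-(3-methylbut-2-enyl)-3-(tert-butyldimethylsilyloxy)buta-1,3-diene
Conditions: TBSOTf, Et3N, Et2O, 0 °C
Reagents that add atoms: tert-butyldimethylsilyl trifluoromethanesulfonate, CC(C)(C)[Si](C)(C)OS(=O)(=O)C(F)(F)F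
Why: Soft enolisation with a silyl triflate and an amine, the usual route to Danishefsky-type dienes, can only occur at the methyl group and retains the enol ether geometry.

Step 10
Reactants: 12 (2S)-2-(2,2-dimethyl-2H-chromen-6-yl)-5-(phenylsulfinyl)-2,3-dihydro-4H-pyran-4-one; 16 (E)-1-methoxy-2-(3-methylbut-2-enyl)-3-(tert-butyldimethylsilyloxy)buta-1,3-diene
Product: 20 Dinklagin A, via cis-fused sulfinyl cycloadduct 17 (not isolated), via 4a-sulfinyl enedione 18 (not isolated), via chromene-4,7-dione keto tautomer 19 (not isolated)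
Conditions: ZnBr2 (1.2 equiv), CH2Cl2, −20 to 0 °C; then CSA (0.2 equiv), 0 °C; cold aq NaHCO3 wash; then CaCO3, PhMe, 70 °C
Reagents that add atoms: none
Why: ZnBr2 bridges the sulfinyl and C4 carbonyl oxygens of 12 and lowers the LUMO of its C5=C6 enol ether bond (the future C4a=C8a), to which the diene adds in an asynchronous [4+2] cycloaddition (or its Michael–Michael equivalent), the CH2 terminus (C8) bonding to C8a and the methoxy-bearing carbon (C5) to C4a; this intermolecular cycloaddition closes the six-membered carbocycle ring A and gives cis-fused 17. The closest known reactions are Lewis-acid-promoted Diels–Alder additions of 2-sulfinyl-2-cycloalkenones and sulfinylquinones to alkoxy-siloxy dienes followed by pyrolytic loss of a sulfenic acid. Catalytic acid then ionises the allylic methoxy group and the silyl group passes to methanol, which gives enone 18 and makes C5 sp2, so that the only β-hydrogen left syn to sulfur is the one at C8a. Gentle warming should then cause syn elimination of benzenesulfenic acid across C4a–C8a to give 19, the keto tautomer of the phenol, which enolises to 20. The transient centres at C4a, C5, C8a and sulfur are all erased, so no facial or endo/exo control is needed and C2 is a spectator. The one selectivity that matters is the orientation of the diene, which polarity fixes because C8a is β to both the ketone and the sulfinyl group while the unsubstituted diene terminus is its most nucleophilic carbon; the sulfoxide is used in place of a sulfone because a thermal syn elimination suits the cis, non-acidic C8a hydrogen whereas a base-induced anti elimination does not.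

**Compound list**

1 | 2-methylbut-3-yn-2-ol | CC(C)(O)C#C | starting material
2 | 4-hydroxybenzaldehyde | O=Cc1ccc(O)cc1 | starting material
3 | 2-methylbut-3-yn-2-yl trifluoroacetate | C#CC(C)(C)OC(=O)C(F)(F)F | intermediate
4 | 4-[(2-methylbut-3-yn-2-yl)oxy]benzaldehyde | C#CC(C)(C)Oc1ccc(C=O)cc1 | intermediate
5 | 4-hydroxy-3-(3-methylbuta-1,2-dien-1-yl)benzaldehyde | O=Cc1ccc(O)c(C=C=C(C)C)c1 | intermediate
6 | 2,2-dimethyl-2H-chromene-6-carbaldehyde | O=Cc1ccc2c(c1)C=CC(C)(C)O2 | intermediate
7 | Danishefsky's diene, (E)-1-methoxy-3-(trimethylsilyloxy)buta-1,3-diene | CO/C=C/C(=C)O[Si](C)(C)C | starting material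
8 | (S,E)-5-(2,2-dimethyl-2H-chromen-6-yl)-1-methoxy-5-(trimethylsilyloxy)pent-1-en-3-one | CO/C=C/C(=O)C[C@H](O[Si](C)(C)C)c1ccc2c(c1)C=CC(C)(C)O2 | intermediate
9 | (S)-2-(2,2-dimethyl-2H-chromen-6-yl)-2,3-dihydro-4H-pyran-4-one | O=C1C=CO[C@H](c2ccc3c(c2)C=CC(C)(C)O3)C1 | intermediate
10 | (S)-2-(2,2-dimethyl-2H-chromen-6-yl)-5-iodo-2,3-dihydro-4H-pyran-4-one | O=C1C(I)=CO[C@H](c2ccc3c(c2)C=CC(C)(C)O3)C1 | intermediate
11 | (S)-2-(2,2-dimethyl-2H-chromen-6-yl)-5-(phenylsulfanyl)-2,3-dihydro-4H-pyran-4-one | O=C1C(Sc2ccccc2)=CO[C@H](c2ccc3c(c2)C=CC(C)(C)O3)C1 | intermediate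
12 | (2S)-2-(2,2-dimethyl-2H-chromen-6-yl)-5-(phenylsulfinyl)-2,3-dihydro-4H-pyran-4-one, both epimers at sulfur | O=C1C(S(=O)c2ccccc2)=CO[C@H](c2ccc3c(c2)C=CC(C)(C)O3)C1 | intermediate
13 | 6-methylhept-5-en-2-one | CC(=O)CCC=C(C)C | starting material
14 | 3-(dimethoxymethyl)-6-methylhept-5-en-2-one, racemic | COC(OC)C(CC=C(C)C)C(C)=O | intermediate
15 | (E)-3-(methoxymethylene)-6-methylhept-5-en-2-one | CO/C=C(CC=C(C)C)/C(C)=O | intermediate
16 | (E)-1-methoxy-2-(3-methylbut-2-enyl)-3-(tert-butyldimethylsilyloxy)buta-1,3-diene | CO/C=C(CC=C(C)C)/C(=C)O[Si](C)(C)C(C)(C)C | intermediate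
17 | (2S)-7-(tert-butyldimethylsilyloxy)-2-(2,2-dimethyl-2H-chromen-6-yl)-5-methoxy-6-(3-methylbut-2-enyl)-4a-(phenylsulfinyl)-2,3,4a,5,8,8a-hexahydro-4H-chromen-4-one, cis-fused, mixture of diastereomers at C4a, C5, C8a and sulfur | O=C1C[C@@H](c2ccc3c(c2)C=CC(C)(C)O3)OC2CC(O[Si](C)(C)C(C)(C)C)=C(CC=C(C)C)C(OC)C12S(=O)c1ccccc1 | intermediate
18 | (2S)-2-(2,2-dimethyl-2H-chromen-6-yl)-6-(3-methylbut-2-enyl)-4a-(phenylsulfinyl)-2,3,8,8a-tetrahydro-4H-chromene-4,7(4aH)-dione, cis-fused, mixture of diastereomers | O=C1C[C@@H](c2ccc3c(c2)C=CC(C)(C)O3)OC2CC(=O)C(CC=C(C)C)=CC12S(=O)c1ccccc1 | intermediate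
19 | (S)-2-(2,2-dimethyl-2H-chromen-6-yl)-6-(3-methylbut-2-enyl)-2,3-dihydro-4H-chromene-4,7(8H)-dione | O=C1C[C@@H](c2ccc3c(c2)C=CC(C)(C)O3)OC2=C1C=C(CC=C(C)C)C(=O)C2 | intermediate
20 | Dinklagin A, (S)-2-(2,2-dimethyl-2H-chromen-6-yl)-7-hydroxy-6-(3-methylbut-2-enyl)chroman-4-one | CC(C)=CCc1cc2c(cc1O)O[C@H](c1ccc3c(c1)C=CC(C)(C)O3)CC2=O | target

**Step count**

Total: 10 steps. Longest linear sequence: 7 steps (steps 1–6 and 10); the diene branch (steps 7–9) is 3 steps.

**Steps most likely to fail, with fallbacks**

1. Step 10. The cycloaddition may be too slow below the temperature at which the sulfoxide begins to eliminate, so that elimination toward the C5 hydrogen of the still-masked adduct (a C4a=C5 enol ether that cannot aromatise) competes. Zinc-assisted ionisation of the benzylic C2–O bond may also erode the enantiomeric purity. The fallback raises the HOMO of the diene instead of lowering the LUMO of 12; it sets out from 15 and 12 and rejoins the route at 18. Amine exchange of 15 with Me2NH (THF, rt) should give (E)-3-[(dimethylamino)methylene]-6-methylhept-5-en-2-one F1. KN(SiMe3)2 and then TBSCl (THF, −78 °C) should convert it into (E)-1-(dimethylamino)-2-(3-methylbut-2-enyl)-3-(tert-butyldimethylsilyloxy)buta-1,3-diene F2. This 1-amino-3-siloxy diene is far more nucleophilic and should add to 12 in toluene between 0 °C and rt without any Lewis acid to give the 5-(dimethylamino) cycloadduct F3. Aqueous HF in MeCN at 0 °C should then expel dimethylamine and the silyl group to give 18, which is warmed as in step 10.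

2. Step 5. Reductive elimination to the C–S bond may be slow on this electron-poor alkenyl palladium species, so that protodeiodination takes over, and prolonged heating may cause reversible opening of ring C with loss of configuration at C2. The fallback closes ring C last with sulfur already in place; it sets out from 6 and rejoins the route at 11.
   - Roskamp homologation of 6 (N2CHCO2Et, SnCl2 cat., CH2Cl2) should give ethyl 3-(2,2-dimethyl-2H-chromen-6-yl)-3-oxopropanoate F4.
   - Asymmetric transfer hydrogenation with RuCl[(S,S)-TsDPEN](p-cymene) in HCO2H/Et3N should give ethyl (S)-3-(2,2-dimethyl-2H-chromen-6-yl)-3-hydroxypropanoate F5. The (S)-carbinol is expected by analogy with acetophenone, and the olefin is left alone.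
   - Excess PhSCH2Li (from PhSMe, n-BuLi, DABCO, THF; addition at −78 °C) should stop at the enolised ketone and give (S)-4-(2,2-dimethyl-2H-chromen-6-yl)-4-hydroxy-1-(phenylsulfanyl)butan-2-one F6.
   - Condensation with Me2NCH(OMe)2 (PhMe, rt) should give the enaminone (S)-1-(dimethylamino)-5-(2,2-dimethyl-2H-chromen-6-yl)-5-hydroxy-2-(phenylsulfanyl)pent-1-en-3-one F7, which should close to 11 on gentle warming with AcOH by oxa-Michael addition and loss of dimethylamine.

3. Step 7. Condensation may occur in part at the methyl group of 13, or the carbenium ion may attack the trisubstituted olefin. The fallback fixes the regiochemistry in an isolable enol ether; it sets out from 13 and rejoins the route at 14. Silylation under equilibrating conditions (Me3SiCl, NaI, Et3N, MeCN, rt) should give mainly the more substituted enol ether (Z)-trimethyl[(6-methylhepta-2,5-dien-2-yl)oxy]silane F8, from which the terminal isomer is removed by distillation. A Mukaiyama-type reaction with HC(OMe)3 and Me3SiOTf (5 mol%) in CH2Cl2 at −78 °C should then give 14.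

**Further compounds**

F1 | step 10 | (E)-3-[(dimethylamino)methylene]-6-methylhept-5-en-2-one | CN(C)/C=C(CC=C(C)C)/C(C)=O
F2 | step 10 | (E)-1-(dimethylamino)-2-(3-methylbut-2-enyl)-3-(tert-butyldimethylsilyloxy)buta-1,3-diene | CN(C)/C=C(CC=C(C)C)/C(=C)O[Si](C)(C)C(C)(C)C
F3 | step 10 | (2S)-7-(tert-butyldimethylsilyloxy)-5-(dimethylamino)-2-(2,2-dimethyl-2H-chromen-6-yl)-6-(3-methylbut-2-enyl)-4a-(phenylsulfinyl)-2,3,4a,5,8,8a-hexahydro-4H-chromen-4-one, cis-fused, mixture of diastereomers | O=C1C[C@@H](c2ccc3c(c2)C=CC(C)(C)O3)OC2CC(O[Si](C)(C)C(C)(C)C)=C(CC=C(C)C)C(N(C)C)C12S(=O)c1ccccc1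
F4 | step 5 | ethyl 3-(2,2-dimethyl-2H-chromen-6-yl)-3-oxopropanoate | CCOC(=O)CC(=O)c1ccc2c(c1)C=CC(C)(C)O2
F5 | step 5 | ethyl (S)-3-(2,2-dimethyl-2H-chromen-6-yl)-3-hydroxypropanoate | CCOC(=O)C[C@H](O)c1ccc2c(c1)C=CC(C)(C)O2
F6 | step 5 | (S)-4-(2,2-dimethyl-2H-chromen-6-yl)-4-hydroxy-1-(phenylsulfanyl)butan-2-one | O=C(CSc1ccccc1)C[C@H](O)c1ccc2c(c1)C=CC(C)(C)O2
F7 | step 5 | (S)-1-(dimethylamino)-5-(2,2-dimethyl-2H-chromen-6-yl)-5-hydroxy-2-(phenylsulfanyl)pent-1-en-3-one | CN(C)C=C(Sc1ccccc1)C(=O)C[C@H](O)c1ccc2c(c1)C=CC(C)(C)O2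
F8 | step 7 | (Z)-trimethyl[(6-methylhepta-2,5-dien-2-yl)oxy]silane | C/C(O[Si](C)(C)C)=C/CC=C(C)C
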